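**Retrosynthetic overview**

1. The β-diketone is cut between the ring acyl carbon and the central CH: a cyclohexene carboxylic acid (as its N-acylbenzotriazole) and the methyl ketone enolate of MOM-protected dehydrozingerone.
2. Ring numbering: C1 (acyl), C2 (4-hydroxy-3-methoxyphenyl), C3, C4=C5, C6 (3,4-dimethoxyphenyl). The feature used is that C2 lies β to C4 and the aryl-bearing C6 is bonded to C5, so with oxygen at C4 and the alkene at C5=C6 the ring is a Robinson-type cyclohexenone.
3. The C4=C5 alkene and the C6–H bond are therefore traced back to the C4 allylic alcohol of that enone by a reductive 1,3-transposition through an allylic diazene.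
4. The enone is cut at C1–C2 (Michael bond) and C5–C6 (aldol condensation bond) into ethyl 3,4-dimethoxybenzoylacetate (C6, C1 and the ester) and the protected benzylideneacetone (C2 to C5).
5. The single carbocycle is formed in step 3. C2 is set by the catalyst, C1 by equilibration, and C6 by intramolecular hydrogen delivery in step 5.

Key step: step 3

Remark on numbering: the Why lines use the ring numbering of the overview (C1 to C6), while the compound names use systematic locants.

Assumption: the amine derived from quinidine is taken to direct the nucleophile to the Re face of the enone β-carbon, by analogy with additions of 1,3-dicarbonyl compounds to benzylideneacetones under cinchona primary amine salts; should the opposite sense be found, the pseudo-enantiomeric amine derived from quinine is used instead.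

**Route**

Step 1
Reactants: 1 dehydrozingerone
Product: 2 (E)-4-[3-methoxy-4-(methoxymethoxy)phenyl]but-3-en-2-one
Conditions: NaH (1.05 equiv), MOMCl, DMF, 0 °C → rt
Reagents that add atoms: chloromethyl methyl ether, COCCl
Why: Williamson-type O-alkylation of the sodium phenoxide by the α-chloro ether (MOM protection); the enone is untouched and no stereocentre is involved.

Step 2
Reactants: 3 3',4'-dimethoxyacetophenone; 4 diethyl carbonate
Product: 5 ethyl 3-(3,4-dimethoxyphenyl)-3-oxopropanoate
Conditions: NaH (2.2 equiv), (EtO)2CO (3 equiv), THF, reflux; then cold aq. HCl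
Reagents that add atoms: none
Why: Crossed Claisen condensation of the ketone enolate with the non-enolisable carbonate, driven by irreversible deprotonation of the β-keto ester formed (this keto ester can also be purchased).

Step 3
Reactants: 5 ethyl 3-(3,4-dimethoxyphenyl)-3-oxopropanoate; 2 (E)-4-[3-methoxy-4-(methoxymethoxy)phenyl]but-3-en-2-one
Product: 8 ethyl (1R,6S)-2-(3,4-dimethoxyphenyl)-6-[3-methoxy-4-(methoxymethoxy)phenyl]-4-oxocyclohex-2-ene-1-carboxylate, via Michael adduct 6 (not isolated), via aldol adduct 7 (not isolated)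
Conditions: 9-amino-9-deoxy-epi-quinidine (20 mol%), CF3CO2H (40 mol%), toluene, 23 → 40 °C; then p-TsOH·H2O (0.5 equiv), 40 °C
Reagents that add atoms: none
Why: The amine condenses with the ketone of 2 to an iminium ion whose β-carbon C2 is attacked by the enol carbon C1 of 5 (C1–C2 bond); the freed methyl ketone, as enamine or enol, then adds through C5 to the aryl ketone carbon C6, and acid ionises the tertiary benzylic alcohol of 7 and removes water. The closest known reaction is the amine-catalysed domino Michael–aldol (Robinson-type) annulation of aroylacetates with benzylideneacetones. The six-membered ring closes in a 6-(enolendo)-exo-trig aldol step. C2 is set by the catalyst, which shields one face of the E-iminium ion so that the nucleophile arrives on the Re face; C1, acidic as the α-carbon of the ester and γ-carbon of the enone, should equilibrate to the isomer with the ester trans to the C2 aryl group, and C6 stays trigonal. The step needs 1,4- over 1,2-addition and a single cyclisation mode: iminium activation with a soft 1,3-dicarbonyl nucleophile secures the former, only the C5-to-C6 aldol gives a six-membered ring, and the carbinol next to the electron-rich arene should dehydrate under acid mild enough to spare the MOM ether.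

Step 4
Reactants: 8 ethyl (1R,6S)-2-(3,4-dimethoxyphenyl)-6-[3-methoxy-4-(methoxymethoxy)phenyl]-4-oxocyclohex-2-ene-1-carboxylate
Product: 9 ethyl (1R,4R,6S)-2-(3,4-dimethoxyphenyl)-4-hydroxy-6-[3-methoxy-4-(methoxymethoxy)phenyl]cyclohex-2-ene-1-carboxylate
Conditions: NaBH4, CeCl3·7H2O, MeOH/THF, −78 → −20 °C; aq. NaHCO3
Reagents that add atoms: none
Why: Luche 1,2-reduction of the enone, with hydride expected on the face of C4 opposite the C2 aryl group (as in other 5-substituted cyclohexenones), so the C4 hydroxyl should form cis to that aryl group; the ester is not reduced.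

Step 5
Reactants: 9 ethyl (1R,4R,6S)-2-(3,4-dimethoxyphenyl)-4-hydroxy-6-[3-methoxy-4-(methoxymethoxy)phenyl]cyclohex-2-ene-1-carboxylate
Product: 12 ethyl (1R,2R,6S)-2-(3,4-dimethoxyphenyl)-6-[3-methoxy-4-(methoxymethoxy)phenyl]cyclohex-3-ene-1-carboxylate, via sulfonylhydrazine 10 (not isolated), via allylic diazene 11 (not isolated)
Conditions: PPh3, diethyl azodicarboxylate, 2-nitrobenzenesulfonylhydrazide (NBSH), N-methylmorpholine, −30 °C; then 23 °C
Reagents that add atoms: none
Why: Mitsunobu displacement of the C4 alcohol by the sulfonamide nitrogen of NBSH goes with inversion and places nitrogen trans to the C2 aryl group; on warming, sulfinic acid is lost and the monoalkyl diazene 11 expels N2 in a suprafacial retro-ene shift (Myers reductive allylic transposition) that delivers hydrogen to C6 on that face and moves the alkene to C4=C5, so the C6 aryl group should end cis to the C2 aryl group and trans to the ester.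

Step 6
Reactants: 12 ethyl (1R,2R,6S)-2-(3,4-dimethoxyphenyl)-6-[3-methoxy-4-(methoxymethoxy)phenyl]cyclohex-3-ene-1-carboxylate
Product: 13 (1R,2R,6S)-2-(3,4-dimethoxyphenyl)-6-[3-methoxy-4-(methoxymethoxy)phenyl]cyclohex-3-ene-1-carboxylic acid
Conditions: LiOH·H2O, THF/MeOH/H2O, 60 °C; then cold 0.5 M HCl to pH 4
Reagents that add atoms: lithium hydroxide, [Li+].[OH-]
Why: Saponification of the ethyl ester by acyl–oxygen cleavage; the MOM ethers and the isolated alkene are inert to hydroxide, and C1, should it epimerise, returns to the all-equatorial arrangement trans to both aryl groups.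

Step 7
Reactants: 13 (1R,2R,6S)-2-(3,4-dimethoxyphenyl)-6-[3-methoxy-4-(methoxymethoxy)phenyl]cyclohex-3-ene-1-carboxylic acid
Product: 14 (1H-benzotriazol-1-yl)[(1R,2R,6S)-2-(3,4-dimethoxyphenyl)-6-[3-methoxy-4-(methoxymethoxy)phenyl]cyclohex-3-en-1-yl]methanone
Conditions: 1H-benzotriazole, DCC, CH2Cl2, 0 °C → rt
Reagents that add atoms: 1H-benzotriazole, c1ccc2[nH]nnc2c1
Why: Carbodiimide activation of the acid and capture of the O-acylisourea by benzotriazole gives the isolable N-acylbenzotriazole under neutral conditions that spare the MOM ethers.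

Step 8
Reactants: 14 (1H-benzotriazol-1-yl)[(1R,2R,6S)-2-(3,4-dimethoxyphenyl)-6-[3-methoxy-4-(methoxymethoxy)phenyl]cyclohex-3-en-1-yl]methanone; 2 (E)-4-[3-methoxy-4-(methoxymethoxy)phenyl]but-3-en-2-one
Product: 16 (2Z,4E)-1-[(1R,2R,6S)-2-(3,4-dimethoxyphenyl)-6-[3-methoxy-4-(methoxymethoxy)phenyl]cyclohex-3-en-1-yl]-3-hydroxy-5-[3-methoxy-4-(methoxymethoxy)phenyl]penta-2,4-dien-1-one, via lithium enolate 15 (not isolated)
Conditions: 2 (2.2 equiv), LiN(SiMe3)2 (2.2 equiv), THF, −78 °C; then 14, −78 → 0 °C; aq. NH4Cl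
Reagents that add atoms: none
Why: Crossed Claisen-type C-acylation of the kinetic lithium enolate of the methyl ketone by the N-acylbenzotriazole; the second equivalent of enolate deprotonates the β-diketone as it forms, which stops further acylation, and C1 keeps the thermodynamically preferred configuration trans to both aryl groups.

Step 9
Reactants: 16 (2Z,4E)-1-[(1R,2R,6S)-2-(3,4-dimethoxyphenyl)-6-[3-methoxy-4-(methoxymethoxy)phenyl]cyclohex-3-en-1-yl]-3-hydroxy-5-[3-methoxy-4-(methoxymethoxy)phenyl]penta-2,4-dien-1-one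
Product: 17 (2Z,4E)-1-[(1R,2R,6S)-2-(3,4-dimethoxyphenyl)-6-(4-hydroxy-3-methoxyphenyl)cyclohex-3-en-1-yl]-3-hydroxy-5-(4-hydroxy-3-methoxyphenyl)penta-2,4-dien-1-one (CNP0290899.1)
Conditions: conc. HCl (cat.), MeOH/THF, rt → 40 °C
Reagents that add atoms: none
Why: Acid-catalysed acetal exchange with methanol removes both aryl MOM ethers; the enolised β-diketone, the styryl enone and the ring alkene should not react under dilute acid at this temperature.

**Compound list**

1 | dehydrozingerone, (E)-4-(4-hydroxy-3-methoxyphenyl)but-3-en-2-one | COc1cc(/C=C/C(C)=O)ccc1O | starting material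
2 | (E)-4-[3-methoxy-4-(methoxymethoxy)phenyl]but-3-en-2-one | CC(=O)/C=C/c1ccc(OCOC)c(OC)c1 | intermediate
3 | 3',4'-dimethoxyacetophenone | CC(=O)c1ccc(OC)c(OC)c1 | starting material
4 | diethyl carbonate | CCOC(=O)OCC | starting material
5 | ethyl 3-(3,4-dimethoxyphenyl)-3-oxopropanoate | CCOC(=O)CC(=O)c1ccc(OC)c(OC)c1 | intermediate
6 | Michael adduct, ethyl (3S)-2-(3,4-dimethoxybenzoyl)-3-[3-methoxy-4-(methoxymethoxy)phenyl]-5-oxohexanoate (both C2 epimers) | CCOC(=O)C(C(=O)c1ccc(OC)c(OC)c1)[C@@H](c1ccc(OCOC)c(OC)c1)CC(C)=O | intermediate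
7 | aldol adduct, ethyl (1R,2S,6S)-2-(3,4-dimethoxyphenyl)-2-hydroxy-6-[3-methoxy-4-(methoxymethoxy)phenyl]-4-oxocyclohexane-1-carboxylate | CCOC(=O)[C@@H]1[C@@H](c2ccc(OCOC)c(OC)c2)CC(=O)C[C@@]1(O)c1ccc(OC)c(OC)c1 | intermediate
8 | ethyl (1R,6S)-2-(3,4-dimethoxyphenyl)-6-[3-methoxy-4-(methoxymethoxy)phenyl]-4-oxocyclohex-2-ene-1-carboxylate | CCOC(=O)[C@@H]1[C@@H](c2ccc(OCOC)c(OC)c2)CC(=O)C=C1c1ccc(OC)c(OC)c1 | intermediate
9 | ethyl (1R,4R,6S)-2-(3,4-dimethoxyphenyl)-4-hydroxy-6-[3-methoxy-4-(methoxymethoxy)phenyl]cyclohex-2-ene-1-carboxylate | CCOC(=O)[C@@H]1[C@@H](c2ccc(OCOC)c(OC)c2)C[C@@H](O)C=C1c1ccc(OC)c(OC)c1 | intermediate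
10 | sulfonylhydrazine, ethyl (1R,4S,6S)-2-(3,4-dimethoxyphenyl)-6-[3-methoxy-4-(methoxymethoxy)phenyl]-4-[1-(2-nitrophenylsulfonyl)hydrazinyl]cyclohex-2-ene-1-carboxylate | CCOC(=O)[C@@H]1[C@@H](c2ccc(OCOC)c(OC)c2)C[C@H](N(N)S(=O)(=O)c2ccccc2[N+](=O)[O-])C=C1c1ccc(OC)c(OC)c1 | intermediate
11 | allylic diazene, ethyl (1R,4S,6S)-4-diazenyl-2-(3,4-dimethoxyphenyl)-6-[3-methoxy-4-(methoxymethoxy)phenyl]cyclohex-2-ene-1-carboxylate | CCOC(=O)[C@@H]1[C@@H](c2ccc(OCOC)c(OC)c2)C[C@H](N=N)C=C1c1ccc(OC)c(OC)c1 | intermediate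
12 | ethyl (1R,2R,6S)-2-(3,4-dimethoxyphenyl)-6-[3-methoxy-4-(methoxymethoxy)phenyl]cyclohex-3-ene-1-carboxylate | CCOC(=O)[C@@H]1[C@@H](c2ccc(OCOC)c(OC)c2)CC=C[C@H]1c1ccc(OC)c(OC)c1 | intermediate
13 | (1R,2R,6S)-2-(3,4-dimethoxyphenyl)-6-[3-methoxy-4-(methoxymethoxy)phenyl]cyclohex-3-ene-1-carboxylic acid | OC(=O)[C@@H]1[C@@H](c2ccc(OCOC)c(OC)c2)CC=C[C@H]1c1ccc(OC)c(OC)c1 | intermediate
14 | (1H-benzotriazol-1-yl)[(1R,2R,6S)-2-(3,4-dimethoxyphenyl)-6-[3-methoxy-4-(methoxymethoxy)phenyl]cyclohex-3-en-1-yl]methanone | O=C(n1nnc2ccccc12)[C@@H]1[C@@H](c2ccc(OCOC)c(OC)c2)CC=C[C@H]1c1ccc(OC)c(OC)c1 | intermediate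
15 | lithium enolate of 2, lithium (E)-4-[3-methoxy-4-(methoxymethoxy)phenyl]buta-1,3-dien-2-olate | [Li]OC(=C)/C=C/c1ccc(OCOC)c(OC)c1 | intermediate
16 | (2Z,4E)-1-[(1R,2R,6S)-2-(3,4-dimethoxyphenyl)-6-[3-methoxy-4-(methoxymethoxy)phenyl]cyclohex-3-en-1-yl]-3-hydroxy-5-[3-methoxy-4-(methoxymethoxy)phenyl]penta-2,4-dien-1-one (enol form of the β-diketone) | COCOc1ccc(/C=C/C(O)=C/C(=O)[C@@H]2[C@@H](c3ccc(OCOC)c(OC)c3)CC=C[C@H]2c2ccc(OC)c(OC)c2)cc1OC | intermediate
17 | (2Z,4E)-1-[(1R,2R,6S)-2-(3,4-dimethoxyphenyl)-6-(4-hydroxy-3-methoxyphenyl)cyclohex-3-en-1-yl]-3-hydroxy-5-(4-hydroxy-3-methoxyphenyl)penta-2,4-dien-1-one, CNP0290899.1 | COc1cc(/C=C/C(O)=C/C(=O)[C@@H]2[C@@H](c3ccc(O)c(OC)c3)CC=C[C@H]2c2ccc(OC)c(OC)c2)ccc1O | target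

**Step count and risk**

Total step count: 9. Longest linear sequence: 8 steps (steps 1, 3, 4, 5, 6, 7, 8, 9; equally 2, 3 to 9).

Steps most likely to fail:

Step 5. The allylic alcohol is activated next to an electron-rich styrene, so the oxyphosphonium intermediate may ionise before the hydrazide attacks; this would erode the inversion at C4 or lead to elimination to a diene. Fallback: starting from 9, the alcohol is acylated (ClCO2Me, pyridine, CH2Cl2, 0 °C) to the allylic methyl carbonate F1. This is treated with Pd(OAc)2, PBu3 and HCO2H/Et3N in THF: zerovalent palladium ionises the carbonate from the face anti to it, and the palladium hydride formed from formate should deliver hydrogen from the metal face to the aryl-bearing terminus C6, which is the face trans to the C2 aryl group. This palladium-catalysed formate hydrogenolysis with allylic transposition rejoins the route at 12.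

Step 3. Face selection in the iminium addition may be insufficient, or closure onto the electron-rich, enolisable aryl ketone may stall so that prolonged acid treatment starts to remove the MOM ether. Fallback: starting from 5 and 2, the annulation is run without a chiral catalyst (NaOEt 0.2 equiv, EtOH, 0 → 23 °C; then p-TsOH·H2O, toluene, 40 °C). This passes through 6 together with the enantiomeric Michael adduct F2 and 7 together with the enantiomeric aldol adduct F3, and gives 8 together with the enantiomeric cyclohexenone F4 as a racemate. The racemate is resolved by preparative chromatography on a chiral stationary phase, F4 is discarded, and the route is rejoined at 8.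

Step 8. The acyl carbon of 14 sits between two aryl-bearing carbons, so attack by the enolate may be slow and give way to O-acylation or self-condensation of the enolate. Fallback: starting from 12, the ester is reduced (i-Bu2AlH, CH2Cl2, −78 → 0 °C) to the primary alcohol F5 and oxidised (Dess–Martin periodinane, NaHCO3, CH2Cl2) to the aldehyde F6. Aldol addition of lithium enolate 15 (THF, −78 °C) to this less hindered electrophile gives the β-hydroxy ketone F7 as a mixture of carbinol epimers, and a second Dess–Martin oxidation gives the β-diketone, rejoining the route at 16.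

**Further compounds**

F1 | step 5 | ethyl (1R,4R,6S)-2-(3,4-dimethoxyphenyl)-4-[(methoxycarbonyl)oxy]-6-[3-methoxy-4-(methoxymethoxy)phenyl]cyclohex-2-ene-1-carboxylate | CCOC(=O)[C@@H]1[C@@H](c2ccc(OCOC)c(OC)c2)C[C@@H](OC(=O)OC)C=C1c1ccc(OC)c(OC)c1
F2 | step 3 | ethyl (3R)-2-(3,4-dimethoxybenzoyl)-3-[3-methoxy-4-(methoxymethoxy)phenyl]-5-oxohexanoate | CCOC(=O)C(C(=O)c1ccc(OC)c(OC)c1)[C@H](c1ccc(OCOC)c(OC)c1)CC(C)=O
F3 | step 3 | ethyl (1S,2R,6R)-2-(3,4-dimethoxyphenyl)-2-hydroxy-6-[3-methoxy-4-(methoxymethoxy)phenyl]-4-oxocyclohexane-1-carboxylate | CCOC(=O)[C@H]1[C@H](c2ccc(OCOC)c(OC)c2)CC(=O)C[C@]1(O)c1ccc(OC)c(OC)c1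
F4 | step 3 | ethyl (1S,6R)-2-(3,4-dimethoxyphenyl)-6-[3-methoxy-4-(methoxymethoxy)phenyl]-4-oxocyclohex-2-ene-1-carboxylate | CCOC(=O)[C@H]1[C@H](c2ccc(OCOC)c(OC)c2)CC(=O)C=C1c1ccc(OC)c(OC)c1
F5 | step 8 | [(1R,2R,6S)-2-(3,4-dimethoxyphenyl)-6-[3-methoxy-4-(methoxymethoxy)phenyl]cyclohex-3-en-1-yl]methanol | OC[C@@H]1[C@@H](c2ccc(OCOC)c(OC)c2)CC=C[C@H]1c1ccc(OC)c(OC)c1
F6 | step 8 | (1R,2R,6S)-2-(3,4-dimethoxyphenyl)-6-[3-methoxy-4-(methoxymethoxy)phenyl]cyclohex-3-ene-1-carbaldehyde | O=C[C@@H]1[C@@H](c2ccc(OCOC)c(OC)c2)CC=C[C@H]1c1ccc(OC)c(OC)c1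
F7 | step 8 | (E)-5-[(1R,2R,6S)-2-(3,4-dimethoxyphenyl)-6-[3-methoxy-4-(methoxymethoxy)phenyl]cyclohex-3-en-1-yl]-5-hydroxy-1-[3-methoxy-4-(methoxymethoxy)phenyl]pent-1-en-3-one (both carbinol epimers) | COCOc1ccc(/C=C/C(=O)CC(O)[C@@H]2[C@@H](c3ccc(OCOC)c(OC)c3)CC=C[C@H]2c2ccc(OC)c(OC)c2)cc1OC
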